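**Strategy.** Both trans-2,3-diaryl-2,3-dihydrobenzofurans are disconnected at O1–C2 and C2–C3 into an ortho-quinone methide and a benzylic sulfonium ylide that carries a chiral sulfide. The key step exploits the ortho pair phenol O1′ / benzylic C3′ on the central resorcinol ring (C7a′ and C3a′ of the dihydrofuran bearing the 2,4-dihydroxyphenyl group): the quinone methide, released from an ortho-(sulfonylmethyl)phenol, accepts the ylide at C3′, and the phenoxide then displaces the sulfide at C2′, closing that furan ring through O1′–C2′ and setting both stereocentres in one operation. The same annulation then joins this unit to the stilbene-bearing ring; debenzylation ends the route.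

Key step: step 8

Locants: primed locants (O1′, C2′, C3′, C3a′, C7a′) belong to the dihydrobenzofuran that carries the 2,4-dihydroxyphenyl group; unprimed locants belong to the dihydrobenzofuran fused to the stilbene ring.

Assumption: the sense of induction of the isothiocineole sulfide is taken from a transition-state model of its benzylides (ylide aryl syn to the sulfur lone pair, electrophile entering on the face remote from the gem-dimethyl carbon). This predicts the (S) configuration at the ylide-derived carbon in steps 8 and 16. If the opposite sense were found, the enantiomeric sulfide from (S)-limonene would be used in steps 2 and 10 with no other change.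

**Step 1**
Reactants: 1 2,4-bis(benzyloxy)benzaldehyde
Product: 2 [2,4-bis(benzyloxy)phenyl]methanol
Conditions: NaBH4, MeOH/THF, 0 °C
Reagents that add atoms: none
Why: Hydride reduction of the aryl aldehyde (NaBH4 reduction) leaves the benzyl ethers untouched and creates no stereocentre.

**Step 2**
Reactants: 2 [2,4-bis(benzyloxy)phenyl]methanol; 3 (1R,4R,5R)-isothiocineole
Product: 4 (1R,4R,5R,6R)-6-[2,4-bis(benzyloxy)benzyl]-4,7,7-trimethyl-6-thiabicyclo[3.2.1]octan-6-ium tetrafluoroborate
Conditions: HBF4·OEt2 (1 equiv), CH2Cl2, 0 °C; precipitation with Et2O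
Reagents that add atoms: tetrafluoroboric acid, [H+].F[B-](F)(F)F
Why: Acid-promoted ionisation of the electron-rich benzylic alcohol and capture by sulfur (SN1 S-alkylation) is reversible and should settle on the exo S-benzyl salt, so that sulfur becomes a single stereocentre.

**Step 3**
Reactants: 5 methyl 2,4-dihydroxybenzoate
Product: 6 methyl 3-formyl-2,4-dihydroxybenzoate
Conditions: hexamethylenetetramine, CF3CO2H, reflux; then aq. HCl, 60 °C
Reagents that add atoms: hexamethylenetetramine, C1N2CN3CN1CN(C2)C3; water, O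
Why: Duff ortho-formylation should deliver the iminium electrophile to C3, the position ortho to both hydroxyls of the chelated resorcinol ester, and hydrolysis then gives the aldehyde.

**Step 4**
Reactants: 6 methyl 3-formyl-2,4-dihydroxybenzoate
Product: 7 methyl 4-(benzyloxy)-3-formyl-2-hydroxybenzoate
Conditions: BnBr (1.05 equiv), K2CO3 (1.1 equiv), acetone, rt
Reagents that add atoms: benzyl bromide, BrCc1ccccc1
Why: Williamson etherification should occur at the more accessible and more acidic 4-OH (para to the ester), because the 2-OH is buried between the ester and formyl groups and chelated to the ester carbonyl.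

**Step 5**
Reactants: 8 1-bromo-3,5-bis(benzyloxy)benzene
Product: 9 [3,5-bis(benzyloxy)phenyl]magnesium bromide (titrated THF stock solution, kept under argon, used in steps 6 and 14)
Conditions: Mg turnings (I2 crystal), THF, 50 °C; titration
Reagents that add atoms: magnesium, [Mg]
Why: Grignard formation by insertion of magnesium into the aryl C–Br bond tolerates the aryl benzyl ethers and gives one batch of reagent for both carbinol-forming steps.

**Step 6**
Reactants: 7 methyl 4-(benzyloxy)-3-formyl-2-hydroxybenzoate; 9 [3,5-bis(benzyloxy)phenyl]magnesium bromide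
Product: 10 methyl 4-(benzyloxy)-3-{[3,5-bis(benzyloxy)phenyl](hydroxy)methyl}-2-hydroxybenzoate (racemic)
Conditions: 9 (2.3 equiv, THF solution) added to 7, THF, −78 → −20 °C; aq. NH4Cl
Reagents that add atoms: none
Why: Grignard addition, in which the first equivalent forms the magnesium phenoxide and the second adds to the aldehyde, which is far more electrophilic than the phenoxide-deactivated ester at low temperature; the racemic carbinol centre is erased in step 8.

**Step 7**
Reactants: 10 methyl 4-(benzyloxy)-3-{[3,5-bis(benzyloxy)phenyl](hydroxy)methyl}-2-hydroxybenzoate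
Product: 11 methyl 4-(benzyloxy)-3-{[3,5-bis(benzyloxy)phenyl](4-methylbenzenesulfonyl)methyl}-2-hydroxybenzoate (racemic)
Conditions: p-TolSO2H (2 equiv), CH2Cl2, rt
Reagents that add atoms: 4-methylbenzenesulfinic acid, Cc1ccc(cc1)S(=O)O
Why: Acid-mediated SN1 substitution of the doubly benzylic ortho-hydroxy carbinol by sulfinate sulfur (through the protonated quinone methide) should give a stable, crystalline quinone methide precursor.

**Step 8**
Reactants: 11 methyl 4-(benzyloxy)-3-{[3,5-bis(benzyloxy)phenyl](4-methylbenzenesulfonyl)methyl}-2-hydroxybenzoate; 4 (1R,4R,5R,6R)-6-[2,4-bis(benzyloxy)benzyl]-4,7,7-trimethyl-6-thiabicyclo[3.2.1]octan-6-ium tetrafluoroborate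
Product: 14 methyl (2S,3S)-4-(benzyloxy)-2-[2,4-bis(benzyloxy)phenyl]-3-[3,5-bis(benzyloxy)phenyl]-2,3-dihydro-1-benzofuran-7-carboxylate (trans), via ortho-quinone methide 12 (not isolated), via sulfonium ylide 13 (not isolated)
Conditions: Cs2CO3 (3 equiv), MeCN/CH2Cl2, 0 °C, 11 first; then 4 (1.3 equiv) in portions, 0 °C → rt
Reagents that add atoms: none
Why: Cs2CO3 deprotonates the salicylate phenol of 11, sulfinate leaves by 1,4-elimination to give ortho-quinone methide 12, and carbonate converts 4 into the semi-stabilised benzylide 13, which adds through carbon to the exocyclic methide carbon (C3′) under the drive of re-aromatisation, after which the phenoxide displaces the neutral sulfide from C2′ with inversion. The closest known reaction type is the [4+1] annulation of ortho-quinone methides with sulfur ylides (a Michael-initiated ring closure), run here with a chiral sulfonium benzylide of the kind used for asymmetric epoxidation. The dihydrofuran ring closes in the 5-exo-tet mode through the O1′–C2′ bond. C2′ is controlled by the sulfide, whose bicyclic frame fixes the ylide conformation and shields the face next to the gem-dimethyl carbon, and C3′ is set in the addition, which should pass through the open anti-periplanar arrangement that leads to the trans ring; any ionising character in the closure also converges on the trans isomer. The step needs O2-versus-O4 regioselectivity, secured because only the free 2-OH can become the quinone methide carbonyl and close the ring while O4 is benzylated, and conjugate instead of carbonyl addition, secured by re-aromatisation.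

**Step 9**
Reactants: 14 methyl (2S,3S)-4-(benzyloxy)-2-[2,4-bis(benzyloxy)phenyl]-3-[3,5-bis(benzyloxy)phenyl]-2,3-dihydro-1-benzofuran-7-carboxylate
Product: 15 {(2S,3S)-4-(benzyloxy)-2-[2,4-bis(benzyloxy)phenyl]-3-[3,5-bis(benzyloxy)phenyl]-2,3-dihydro-1-benzofuran-7-yl}methanol
Conditions: LiAlH4, THF, 0 °C
Reagents that add atoms: none
Why: LiAlH4 reduction of the aryl ester to the benzylic alcohol leaves the ethers and both stereocentres untouched.

**Step 10**
Reactants: 15 {(2S,3S)-4-(benzyloxy)-2-[2,4-bis(benzyloxy)phenyl]-3-[3,5-bis(benzyloxy)phenyl]-2,3-dihydro-1-benzofuran-7-yl}methanol; 3 (1R,4R,5R)-isothiocineole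
Product: 16 (1R,4R,5R,6R)-6-({(2S,3S)-4-(benzyloxy)-2-[2,4-bis(benzyloxy)phenyl]-3-[3,5-bis(benzyloxy)phenyl]-2,3-dihydro-1-benzofuran-7-yl}methyl)-4,7,7-trimethyl-6-thiabicyclo[3.2.1]octan-6-ium tetrafluoroborate
Conditions: 3 (1.2 equiv), HBF4·OEt2 (1.0 equiv), CH2Cl2, −40 → 0 °C; precipitation with Et2O
Reagents that add atoms: tetrafluoroboric acid, [H+].F[B-](F)(F)F
Why: The same SN1 S-alkylation as in step 2 should be selective because the alcohol oxygen is the most basic site, and any reversible opening at C2′ could only re-close to the same trans ring since O4 is benzylated.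

**Step 11**
Reactants: 17 4-bromo-2,6-difluorobenzaldehyde
Product: 18 2,6-bis(benzyloxy)-4-bromobenzaldehyde
Conditions: BnOH (2.2 equiv), NaH, THF/DMF, 0 °C → rt
Reagents that add atoms: benzyl alcohol, OCc1ccccc1
Why: Double nucleophilic aromatic substitution (SNAr) should be easy because both fluorides are ortho to the formyl group.

**Step 12**
Reactants: 18 2,6-bis(benzyloxy)-4-bromobenzaldehyde; 19 1-(benzyloxy)-4-ethenylbenzene
Product: 20 2,6-bis(benzyloxy)-4-[(E)-2-(4-(benzyloxy)phenyl)ethenyl]benzaldehyde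
Conditions: Pd(OAc)2, P(o-tol)3, Et3N, DMF, 100 °C
Reagents that add atoms: none
Why: Mizoroki–Heck reaction of the aryl bromide activated by the para formyl group, in which syn insertion and syn β-hydride elimination should give the E-stilbene.

**Step 13**
Reactants: 20 2,6-bis(benzyloxy)-4-[(E)-2-(4-(benzyloxy)phenyl)ethenyl]benzaldehyde
Product: 21 2-(benzyloxy)-6-hydroxy-4-[(E)-2-(4-(benzyloxy)phenyl)ethenyl]benzaldehyde
Conditions: MgBr2·OEt2 (1.5 equiv), toluene/Et2O, rt → 40 °C; aq. HCl
Reagents that add atoms: none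
Why: Chelation-controlled debenzylation ortho to the carbonyl by MgBr2 should stop after one ether, because the magnesium phenoxide–aldehyde chelate deactivates the second ortho ether and the remote 4′-ether is not chelated.

**Step 14**
Reactants: 21 2-(benzyloxy)-6-hydroxy-4-[(E)-2-(4-(benzyloxy)phenyl)ethenyl]benzaldehyde; 9 [3,5-bis(benzyloxy)phenyl]magnesium bromide
Product: 22 3-(benzyloxy)-2-{[3,5-bis(benzyloxy)phenyl](hydroxy)methyl}-5-[(E)-2-(4-(benzyloxy)phenyl)ethenyl]phenol (racemic)
Conditions: 9 (2.3 equiv, THF solution) added to 21, THF, −78 → −20 °C; aq. NH4Cl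
Reagents that add atoms: none
Why: Grignard addition to the aldehyde after phenoxide formation, as in step 6; the racemic carbinol centre is erased in step 16.

**Step 15**
Reactants: 22 3-(benzyloxy)-2-{[3,5-bis(benzyloxy)phenyl](hydroxy)methyl}-5-[(E)-2-(4-(benzyloxy)phenyl)ethenyl]phenol
Product: 23 3-(benzyloxy)-2-{[3,5-bis(benzyloxy)phenyl](4-methylbenzenesulfonyl)methyl}-5-[(E)-2-(4-(benzyloxy)phenyl)ethenyl]phenol (racemic)
Conditions: p-TolSO2H (2 equiv), CH2Cl2, rt
Reagents that add atoms: 4-methylbenzenesulfinic acid, Cc1ccc(cc1)S(=O)O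
Why: SN1 substitution of the ionisable carbinol by sulfinate, as in step 7.

**Step 16**
Reactants: 23 3-(benzyloxy)-2-{[3,5-bis(benzyloxy)phenyl](4-methylbenzenesulfonyl)methyl}-5-[(E)-2-(4-(benzyloxy)phenyl)ethenyl]phenol; 16 (1R,4R,5R,6R)-6-({(2S,3S)-4-(benzyloxy)-2-[2,4-bis(benzyloxy)phenyl]-3-[3,5-bis(benzyloxy)phenyl]-2,3-dihydro-1-benzofuran-7-yl}methyl)-4,7,7-trimethyl-6-thiabicyclo[3.2.1]octan-6-ium tetrafluoroborate
Product: 26 nona-O-benzylgnetumontanin B [(2S,3S)-4-(benzyloxy)-2-{(2S,3S)-4-(benzyloxy)-2-[2,4-bis(benzyloxy)phenyl]-3-[3,5-bis(benzyloxy)phenyl]-2,3-dihydro-1-benzofuran-7-yl}-3-[3,5-bis(benzyloxy)phenyl]-6-[(E)-2-(4-(benzyloxy)phenyl)ethenyl]-2,3-dihydro-1-benzofuran], via ortho-quinone methide 24 (not isolated), via sulfonium ylide 25 (not isolated)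
Conditions: Cs2CO3 (3 equiv), MeCN/CH2Cl2, 0 °C, 23 first; then 16 (1.2 equiv) in portions, 0 °C → rt
Reagents that add atoms: none
Why: A second [4+1] annulation of an ortho-quinone methide with a chiral sulfonium benzylide (mechanism of step 8) closes O1–C2 in the 5-exo-tet mode, the sulfide setting C2 as S and the trans-selective addition setting C3 independently of the remote lower ring, while only the free phenol oxygen of the stilbene ring can react.

**Step 17**
Reactants: 26 nona-O-benzylgnetumontanin B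
Product: 27 gnetumontanin B
Conditions: BCl3 (excess), C6HMe5 (excess), CH2Cl2, −78 °C; MeOH quench at −78 °C, then aq. work-up
Reagents that add atoms: none
Why: Lewis-acid debenzylation with BCl3 and pentamethylbenzene as a non-basic benzyl-cation scavenger at −78 °C should spare the stilbene double bond and the four dihydrofuran stereocentres.

**Compound list**

1 | 2,4-bis(benzyloxy)benzaldehyde | O=Cc1ccc(OCc2ccccc2)cc1OCc1ccccc1 | starting material
2 | [2,4-bis(benzyloxy)phenyl]methanol | OCc1ccc(OCc2ccccc2)cc1OCc1ccccc1 | intermediate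
3 | (1R,4R,5R)-4,7,7-trimethyl-6-thiabicyclo[3.2.1]octane (isothiocineole, derived from (R)-limonene) | C[C@@H]1CC[C@@H]2C[C@H]1SC2(C)C | starting material
4 | (1R,4R,5R,6R)-6-[2,4-bis(benzyloxy)benzyl]-4,7,7-trimethyl-6-thiabicyclo[3.2.1]octan-6-ium tetrafluoroborate | C[C@@H]1CC[C@@H]2C[C@H]1[S@@+](Cc1ccc(OCc3ccccc3)cc1OCc1ccccc1)C2(C)C.F[B-](F)(F)F | intermediate
5 | methyl 2,4-dihydroxybenzoate | COC(=O)c1ccc(O)cc1O | starting material
6 | methyl 3-formyl-2,4-dihydroxybenzoate | COC(=O)c1ccc(O)c(C=O)c1O | intermediate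
7 | methyl 4-(benzyloxy)-3-formyl-2-hydroxybenzoate | COC(=O)c1ccc(OCc2ccccc2)c(C=O)c1O | intermediate
8 | 1-bromo-3,5-bis(benzyloxy)benzene | Brc1cc(OCc2ccccc2)cc(OCc2ccccc2)c1 | starting material
9 | [3,5-bis(benzyloxy)phenyl]magnesium bromide (THF stock solution) | Br[Mg]c1cc(OCc2ccccc2)cc(OCc2ccccc2)c1 | intermediate
10 | methyl 4-(benzyloxy)-3-{[3,5-bis(benzyloxy)phenyl](hydroxy)methyl}-2-hydroxybenzoate (racemic) | COC(=O)c1ccc(OCc2ccccc2)c(C(O)c2cc(OCc3ccccc3)cc(OCc3ccccc3)c2)c1O | intermediate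
11 | methyl 4-(benzyloxy)-3-{[3,5-bis(benzyloxy)phenyl](4-methylbenzenesulfonyl)methyl}-2-hydroxybenzoate (racemic) | COC(=O)c1ccc(OCc2ccccc2)c(C(c2cc(OCc3ccccc3)cc(OCc3ccccc3)c2)S(=O)(=O)c2ccc(C)cc2)c1O | intermediate
12 | methyl 4-(benzyloxy)-5-{[3,5-bis(benzyloxy)phenyl]methylidene}-6-oxocyclohexa-1,3-diene-1-carboxylate (ortho-quinone methide) | COC(=O)C1=CC=C(OCc2ccccc2)C(=Cc2cc(OCc3ccccc3)cc(OCc3ccccc3)c2)C1=O | intermediate
13 | sulfonium ylide of 4, [2,4-bis(benzyloxy)phenyl][(1R,4R,5R,6R)-4,7,7-trimethyl-6-thiabicyclo[3.2.1]octan-6-ium-6-yl]methanide | C[C@@H]1CC[C@@H]2C[C@H]1[S@@+]([CH-]c1ccc(OCc3ccccc3)cc1OCc1ccccc1)C2(C)C | intermediate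
14 | methyl (2S,3S)-4-(benzyloxy)-2-[2,4-bis(benzyloxy)phenyl]-3-[3,5-bis(benzyloxy)phenyl]-2,3-dihydro-1-benzofuran-7-carboxylate | COC(=O)c1ccc(OCc3ccccc3)c2c1O[C@H](c1ccc(OCc3ccccc3)cc1OCc1ccccc1)[C@H]2c1cc(OCc2ccccc2)cc(OCc2ccccc2)c1 | intermediate
15 | {(2S,3S)-4-(benzyloxy)-2-[2,4-bis(benzyloxy)phenyl]-3-[3,5-bis(benzyloxy)phenyl]-2,3-dihydro-1-benzofuran-7-yl}methanol | OCc1ccc(OCc3ccccc3)c2c1O[C@H](c1ccc(OCc3ccccc3)cc1OCc1ccccc1)[C@H]2c1cc(OCc2ccccc2)cc(OCc2ccccc2)c1 | intermediate
16 | (1R,4R,5R,6R)-6-({(2S,3S)-4-(benzyloxy)-2-[2,4-bis(benzyloxy)phenyl]-3-[3,5-bis(benzyloxy)phenyl]-2,3-dihydro-1-benzofuran-7-yl}methyl)-4,7,7-trimethyl-6-thiabicyclo[3.2.1]octan-6-ium tetrafluoroborate | C[C@@H]1CC[C@@H]2C[C@H]1[S@@+](Cc1ccc(OCc3ccccc3)c3c1O[C@H](c1ccc(OCc4ccccc4)cc1OCc1ccccc1)[C@H]3c1cc(OCc3ccccc3)cc(OCc3ccccc3)c1)C2(C)C.F[B-](F)(F)F | intermediate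
17 | 4-bromo-2,6-difluorobenzaldehyde | O=Cc1c(F)cc(Br)cc1F | starting material
18 | 2,6-bis(benzyloxy)-4-bromobenzaldehyde | O=Cc1c(OCc2ccccc2)cc(Br)cc1OCc1ccccc1 | intermediate
19 | 1-(benzyloxy)-4-ethenylbenzene | C=Cc1ccc(OCc2ccccc2)cc1 | starting material
20 | 2,6-bis(benzyloxy)-4-[(E)-2-(4-(benzyloxy)phenyl)ethenyl]benzaldehyde | O=Cc1c(OCc2ccccc2)cc(/C=C/c2ccc(OCc3ccccc3)cc2)cc1OCc1ccccc1 | intermediate
21 | 2-(benzyloxy)-6-hydroxy-4-[(E)-2-(4-(benzyloxy)phenyl)ethenyl]benzaldehyde | O=Cc1c(O)cc(/C=C/c2ccc(OCc3ccccc3)cc2)cc1OCc1ccccc1 | intermediate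
22 | 3-(benzyloxy)-2-{[3,5-bis(benzyloxy)phenyl](hydroxy)methyl}-5-[(E)-2-(4-(benzyloxy)phenyl)ethenyl]phenol (racemic) | OC(c1cc(OCc2ccccc2)cc(OCc2ccccc2)c1)c1c(O)cc(/C=C/c2ccc(OCc3ccccc3)cc2)cc1OCc1ccccc1 | intermediate
23 | 3-(benzyloxy)-2-{[3,5-bis(benzyloxy)phenyl](4-methylbenzenesulfonyl)methyl}-5-[(E)-2-(4-(benzyloxy)phenyl)ethenyl]phenol (racemic) | Cc1ccc(cc1)S(=O)(=O)C(c1cc(OCc2ccccc2)cc(OCc2ccccc2)c1)c1c(O)cc(/C=C/c2ccc(OCc3ccccc3)cc2)cc1OCc1ccccc1 | intermediate
24 | 5-(benzyloxy)-6-{[3,5-bis(benzyloxy)phenyl]methylidene}-3-[(E)-2-(4-(benzyloxy)phenyl)ethenyl]cyclohexa-2,4-dien-1-one (ortho-quinone methide) | O=C1C=C(/C=C/c2ccc(OCc3ccccc3)cc2)C=C(OCc2ccccc2)C1=Cc1cc(OCc2ccccc2)cc(OCc2ccccc2)c1 | intermediate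
25 | sulfonium ylide of 16 | C[C@@H]1CC[C@@H]2C[C@H]1[S@@+]([CH-]c1ccc(OCc3ccccc3)c3c1O[C@H](c1ccc(OCc4ccccc4)cc1OCc1ccccc1)[C@H]3c1cc(OCc3ccccc3)cc(OCc3ccccc3)c1)C2(C)C | intermediate
26 | nona-O-benzylgnetumontanin B, (2S,3S,2′S,3′S) | c5ccccc5COc1ccc(/C=C/c2cc(OCc5ccccc5)c3c(c2)O[C@H](c2ccc(OCc5ccccc5)c4c2O[C@H](c2ccc(OCc5ccccc5)cc2OCc2ccccc2)[C@H]4c2cc(OCc5ccccc5)cc(OCc5ccccc5)c2)[C@H]3c2cc(OCc5ccccc5)cc(OCc5ccccc5)c2)cc1 | intermediate
27 | gnetumontanin B | Oc1ccc(/C=C/c2cc(O)c3c(c2)O[C@H](c2ccc(O)c4c2O[C@H](c2ccc(O)cc2O)[C@H]4c2cc(O)cc(O)c2)[C@H]3c2cc(O)cc(O)c2)cc1 | target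

**Totals.** Total step count: 17. Longest linear sequence: 9 steps (steps 3, 4, 6, 7, 8, 9, 10, 16, 17).

**Steps most likely to fail**

1. Step 8. The hindered chiral ylide may discriminate poorly between its two faces or between the approach geometries that lead to trans and cis rings, and slow ylide formation would let the quinone methide oligomerise. Fallback: reagent control is replaced by resolution. It sets out from 2 and 11. Alcohol 2 is alkylated onto tetrahydrothiophene (HBF4·OEt2, CH2Cl2) to give the small achiral salt 1-[2,4-bis(benzyloxy)benzyl]thiolan-1-ium tetrafluoroborate F1. Annulation of 11 with F1 (Cs2CO3, MeCN/CH2Cl2) should give the racemic trans ester, that is 14 together with methyl (2R,3R)-4-(benzyloxy)-2-[2,4-bis(benzyloxy)phenyl]-3-[3,5-bis(benzyloxy)phenyl]-2,3-dihydro-1-benzofuran-7-carboxylate F2. The two are separated by preparative chromatography on a chiral stationary phase, and the route is rejoined at 14.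

2. Step 16. Addition of the bulky, doubly chiral ylide to the hindered methide carbon may be sluggish, so that the stilbene-conjugated quinone methide decomposes, or reagent control may erode. Fallback: it sets out from 15 and 23. Alcohol 15 is converted with tetrahydrothiophene and HBF4·OEt2 into 1-({(2S,3S)-4-(benzyloxy)-2-[2,4-bis(benzyloxy)phenyl]-3-[3,5-bis(benzyloxy)phenyl]-2,3-dihydro-1-benzofuran-7-yl}methyl)thiolan-1-ium tetrafluoroborate F3. Its unhindered ylide is annulated with 23 (Cs2CO3) to give both trans rings, that is 26 and the (2R,3R,2′S,3′S)-diastereomer of nona-O-benzylgnetumontanin B F4. Because the lower ring is already enantiopure these are diastereomers and are separated on silica, and the route is rejoined at 26.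

3. Step 17. While nine ethers are cleaved, the acid may ionise the C2′–O1′ bond (epimerisation or re-closure) or trigger Friedel–Crafts attack on the protonated stilbene, and cleavage may stay incomplete. Fallback: it sets out from 26 and arrives directly at 27. Debenzylation is done by SN2 attack of thiolate at the nine benzylic carbons under basic, non-ionising conditions (NaSEt in excess, DMF, 90 °C, argon; cold aq. HCl quench). No cation is formed and no new compound is made (F0).

**Further compounds**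

F1 | step 8 | 1-[2,4-bis(benzyloxy)benzyl]thiolan-1-ium tetrafluoroborate | c1ccccc1COc1ccc(C[S+]2CCCC2)c(OCc2ccccc2)c1.F[B-](F)(F)F
F2 | step 8 | methyl (2R,3R)-4-(benzyloxy)-2-[2,4-bis(benzyloxy)phenyl]-3-[3,5-bis(benzyloxy)phenyl]-2,3-dihydro-1-benzofuran-7-carboxylate | COC(=O)c1ccc(OCc3ccccc3)c2c1O[C@@H](c1ccc(OCc3ccccc3)cc1OCc1ccccc1)[C@@H]2c1cc(OCc2ccccc2)cc(OCc2ccccc2)c1
F3 | step 16 | 1-({(2S,3S)-4-(benzyloxy)-2-[2,4-bis(benzyloxy)phenyl]-3-[3,5-bis(benzyloxy)phenyl]-2,3-dihydro-1-benzofuran-7-yl}methyl)thiolan-1-ium tetrafluoroborate | C1CC[S+](C1)Cc1ccc(OCc3ccccc3)c2c1O[C@H](c1ccc(OCc3ccccc3)cc1OCc1ccccc1)[C@H]2c1cc(OCc2ccccc2)cc(OCc2ccccc2)c1.F[B-](F)(F)F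
F4 | step 16 | (2R,3R,2′S,3′S)-diastereomer of nona-O-benzylgnetumontanin B | c5ccccc5COc1ccc(/C=C/c2cc(OCc5ccccc5)c3c(c2)O[C@@H](c2ccc(OCc5ccccc5)c4c2O[C@H](c2ccc(OCc5ccccc5)cc2OCc2ccccc2)[C@H]4c2cc(OCc5ccccc5)cc(OCc5ccccc5)c2)[C@@H]3c2cc(OCc5ccccc5)cc(OCc5ccccc5)c2)cc1
F0 | step 17 | none | none
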